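Readings and results are simulated for substances that don't exist, and the scatter is random.

What will this flask show at its best, and when?

| setting | grey | teal | flask |
|---|---|---|---|
| substrate | 0.61 M | 1.4 M | 0.91 M |
| remark | run made earlier | run made earlier |  |
| time |  |  | 4.0 d |

| run | time / d | target / % | substrate / % |
|---|---|---|---|
| grey | 0.0556 | 13.0 | 68.2 |
| grey | 0.208 | 21.2 | 29.8 |
| grey | 0.625 | 17.7 | 12.2 |
| grey | 2.50 | 4.9 | 2.8 |
| teal | 0.0556 | 10.4 | 63.7 |
| teal | 0.208 | 11.9 | 23.5 |
| teal | 0.625 | 7.4 | 9.3 |
| teal | 2.50 | 2.9 | 2.1 |

(each reading ± 1 percentage point)

- time up to 4.0 d at which target stands highest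
- the amount of target, in percent of the substrate charged, at that time



Where does target end up? Low: the grey run falls from 21.2 % at 0.208 d to 4.9 % at 2.50 d. So the top is a passing one, a matter of kinetic control, and the end state is no guide to it.

When is that top? The highest target reading stands at 0.208 d in grey and 0.208 d in teal, much earlier than the 4.0 d allowed, so I commit to about that time for the flask.

How high? Grey shows 21.2 % from 0.61 M, teal 11.9 % from 1.4 M: a bigger charge, a smaller share. Spread over the logarithm of the charge, that is 7.8 percentage points. Call it the drop per doubling, the points of peak target lost each time the charge is doubled. The flask stands 0.577 doublings above grey, which gives 16.7 %.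

But can two readings make a line? They cannot test it. Each carries 1 point, and a top may hide between sampled times, so my number may stand low.

The forecast says 16.7 % (14.8 % to 18.8 %) at 0.2 d (0.13 d to 0.32 d), by “Interpolating on log concentration”. That is my kind of reading on the same runs, so the likeness checks nothing.

The flask gives 17.7 % at 0.209 d, inside both ranges and 1.00 point above my number.

    substrate ⇌ target + by-product (K = 0.310 M, k = 0.140 h⁻¹)
    substrate ⇌ dormant form (K = 0.580, k = 0.170 h⁻¹)
    substrate + by-product → side product A (k = 0.230 M⁻¹ h⁻¹)
    substrate + target → side product B (k = 0.480 M⁻¹ h⁻¹)

The interpolation carried the weight, and the flask stands 1.1 points under the top of the forecast's range. Now carry the drop, 7.8 points for each factor of 2 in the charge, from this flask to the neighbour charged with 1.5 M of substrate, 0.721 of those factors higher on the logarithm: it gives 12.1 %. The neighbour flask tops out at 12.7 %, somewhat more than that, and at 4.00 d it holds 1.78 % target.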